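Ring B (the saturated ring) is cut at C6–C7 and at C8–C8a (naphthalene numbering of the target, used throughout: C5 carries the methyl group, C8 the side chain). One photoredox radical [4+2] annulation forms both bonds: the C6 radical from an (R)-3-arylbutanoic acid active ester adds to phenyl vinyl sulfone (C6–C7) and the α-sulfonyl C8 radical closes onto C8a, the only free aromatic position ortho to C4a and para to the C3 oxygen. The precursor is an open-chain aryl ester with C5 already set. Elimination, anti hydroboration at C8 and two stereospecific boronate homologations then attach the side chain (C2′, C1′) under reagent control.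

Key step: step 4

Assumption: (S)-BINAP (step 1) and (S)-DTBM-SEGPHOS (step 6) are taken to be the ligand antipodes that give the configurations drawn; the mirror-image ligand is used if the opposite sense is found.

Step 1
Reactants: 1 2,3-dimethoxyphenylboronic acid; 2 methyl (E)-but-2-enoate
Product: 3 methyl (3R)-3-(2,3-dimethoxyphenyl)butanoate
Conditions: Rh(acac)(C2H4)2 (3 mol %), (S)-BINAP (3.3 mol %), 1 (2 equiv), dioxane/H2O 10:1, 100 °C
Reagents that add atoms: none
Why: Rhodium-catalysed asymmetric conjugate addition of an arylboronic acid to an E-enoate (Hayashi–Miyaura reaction), in which the (S)-BINAP arylrhodium species selects one enoate face and so sets C5 as R.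

Step 2
Reactants: 3 methyl (3R)-3-(2,3-dimethoxyphenyl)butanoate
Product: 4 (3R)-3-(2,3-dimethoxyphenyl)butanoic acid
Conditions: LiOH·H2O, THF/MeOH/H2O, rt; then 1 M HCl
Reagents that add atoms: lithium hydroxide, [Li+].[OH-]
Why: Ester saponification; the C5 stereocentre is β to the carbonyl group and is not affected.

Step 3
Reactants: 4 (3R)-3-(2,3-dimethoxyphenyl)butanoic acid
Product: 5 1,3-dioxoisoindolin-2-yl (3R)-3-(2,3-dimethoxyphenyl)butanoate
Conditions: N-hydroxyphthalimide, DIC, DMAP (10 mol %), CH2Cl2, rt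
Reagents that add atoms: N-hydroxyphthalimide, O=C1c2ccccc2C(=O)N1O
Why: Carbodiimide (Steglich-type) esterification gives the N-acyloxyphthalimide needed as a reductively triggered radical precursor.

Step 4
Reactants: 5 1,3-dioxoisoindolin-2-yl (3R)-3-(2,3-dimethoxyphenyl)butanoate; 6 phenyl vinyl sulfone
Product: 7 (4R)-5,6-dimethoxy-4-methyl-1-(phenylsulfonyl)-1,2,3,4-tetrahydronaphthalene (both C1 epimers)
Conditions: fac-Ir(ppy)3 (1 mol %), 6 (2 equiv), DMF (0.05 M), 450 nm LEDs, rt, N2
Reagents that add atoms: none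
Why: Proposed new method: the excited photocatalyst reduces the N-acyloxyphthalimide, loss of CO2 and phthalimide anion frees the primary C6 radical, this adds to the CH2 end of the vinyl sulfone (C6–C7 bond), the electrophilic α-sulfonyl C8 radical attacks the electron-rich arene at C8a (C8–C8a bond), and the cyclohexadienyl radical is oxidised by the oxidised photocatalyst and deprotonated by phthalimide anion, so the cycle is redox-neutral. The closest known reaction types are the photoredox alkyl-arylation of N-arylacrylamides with the same active esters (radical conjugate addition, then homolytic aromatic substitution) and the radical [4+2] tetralin annulations of arene-tethered malonyl or α-keto radicals with alkenes promoted by Mn(OAc)3 or by xanthate transfer; new is the use of an unstabilised alkyl radical with an acceptor alkene in this topology. Ring B closes by six-membered ortho attack of the radical on the arene (the aromatic C4a–C8a bond lies inside the new ring). The new C8 centre is not controlled and need not be, because it becomes sp2 in step 5, while C5 is not touched. The step needs addition to the sulfone to outrun the 1,2-aryl shift of the 2-arylpropyl radical (secured by the excess of a very reactive acceptor) and ring closure to outrun oligomerisation (the α-sulfonyl radical is polarity-mismatched with more vinyl sulfone but matched with the dimethoxyarene), and the regiochemistry is fixed because C8a is the only open position ortho to C4a and lies para to the C3 methoxy group.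

Step 5
Reactants: 7 (4R)-5,6-dimethoxy-4-methyl-1-(phenylsulfonyl)-1,2,3,4-tetrahydronaphthalene
Product: 8 (1R)-7,8-dimethoxy-1-methyl-1,2-dihydronaphthalene
Conditions: KOt-Bu (3 equiv), THF/t-BuOH, 60 °C
Reagents that add atoms: none
Why: Base-induced β-elimination of benzenesulfinate from the benzylic sulfone (E2); only C7 carries β-hydrogen atoms, so both C8 epimers converge on one alkene and the C5 centre is not involved.

Step 6
Reactants: 8 (1R)-7,8-dimethoxy-1-methyl-1,2-dihydronaphthalene
Product: 9 2-[(1R,4R)-5,6-dimethoxy-4-methyl-1,2,3,4-tetrahydronaphthalen-1-yl]-4,4,5,5-tetramethyl-1,3,2-dioxaborolane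
Conditions: CuCl (3 mol %), NaOt-Bu (6 mol %), (S)-DTBM-SEGPHOS (3.3 mol %), HBpin (1.2 equiv), toluene, rt
Reagents that add atoms: pinacolborane, CC1(C)OBOC1(C)C
Why: Copper hydride catalysed Markovnikov hydroboration of the styrene-type double bond (syn Cu–H addition with copper on benzylic C8, then borylation with retention); addition anti to the pseudoaxial C5 methyl group, which the peri C4 methoxy group forces axial, is reinforced by the chiral ligand and sets C8 trans to C5.

Step 7
Reactants: 10 (2R)-3-bromo-2-methylpropan-1-ol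
Product: 11 [(2R)-3-bromo-2-methylpropoxy](tert-butyl)dimethylsilane
Conditions: TBSCl, imidazole, DMF, rt
Reagents that add atoms: tert-butyldimethylsilyl chloride, CC(C)(C)[Si](C)(C)Cl
Why: Silyl protection of the primary alcohol under standard imidazole conditions; the stereocentre (the later C6′) is untouched.

Step 8
Reactants: 11 [(2R)-3-bromo-2-methylpropoxy](tert-butyl)dimethylsilane; 12 oxetane
Product: 14 (5S)-6-[(tert-butyldimethylsilyl)oxy]-5-methylhexan-1-ol, via Grignard reagent 13 (not isolated)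
Conditions: Mg, I2 (cat.), THF, 50 °C; then 12 (1.5 equiv), CuI (10 mol %), −30 °C to rt; aq NH4Cl
Reagents that add atoms: none
Why: Grignard formation followed by copper-catalysed ring opening of oxetane (SN2 at the CH2–O carbon) extends the chain by a 3-hydroxypropyl unit without touching the β-stereocentre.

Step 9
Reactants: 14 (5S)-6-[(tert-butyldimethylsilyl)oxy]-5-methylhexan-1-ol
Product: 15 (5S)-6-[(tert-butyldimethylsilyl)oxy]-5-methylhexyl N,N-diisopropylcarbamate
Conditions: i-Pr2NCOCl (1.3 equiv), Et3N, CH2Cl2, reflux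
Reagents that add atoms: N,N-diisopropylcarbamoyl chloride, CC(C)N(C(C)C)C(=O)Cl
Why: O-Carbamoylation of the primary alcohol gives the N,N-diisopropylcarbamate that directs α-lithiation in the next step.

Step 10
Reactants: 15 (5S)-6-[(tert-butyldimethylsilyl)oxy]-5-methylhexyl N,N-diisopropylcarbamate; 9 2-[(1R,4R)-5,6-dimethoxy-4-methyl-1,2,3,4-tetrahydronaphthalen-1-yl]-4,4,5,5-tetramethyl-1,3,2-dioxaborolane
Product: 18 2-[(1S,5S)-6-[(tert-butyldimethylsilyl)oxy]-1-[(1S,4R)-5,6-dimethoxy-4-methyl-1,2,3,4-tetrahydronaphthalen-1-yl]-5-methylhexyl]-4,4,5,5-tetramethyl-1,3,2-dioxaborolane, via lithiated carbamate 16 (not isolated), via boronate complex 17 (not isolated)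
Conditions: 15 (1.4 equiv), s-BuLi (1.3 equiv), (+)-sparteine (1.4 equiv), Et2O, −78 °C, 5 h; then 9 (1.0 equiv), −78 °C, 1 h; then reflux, 16 h
Reagents that add atoms: none
Why: Lithiation–borylation: (+)-sparteine-controlled deprotonation gives the (R)-α-lithio carbamate, which adds to the boronic ester with retention, and the boronate complex then undergoes stereospecific 1,2-metallate rearrangement (retention in the migrating C8, inversion at the carbenoid carbon), so C2′ is set by the reagent and C8 is carried over unchanged.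

Step 11
Reactants: 18 2-[(1S,5S)-6-[(tert-butyldimethylsilyl)oxy]-1-[(1S,4R)-5,6-dimethoxy-4-methyl-1,2,3,4-tetrahydronaphthalen-1-yl]-5-methylhexyl]-4,4,5,5-tetramethyl-1,3,2-dioxaborolane
Product: 21 (2S,6S)-7-[(tert-butyldimethylsilyl)oxy]-2-[(1S,4R)-5,6-dimethoxy-4-methyl-1,2,3,4-tetrahydronaphthalen-1-yl]-6-methylheptan-1-ol, via chloromethyl boronate complex 19 (not isolated), via homologated boronic ester 20 (not isolated)
Conditions: BrCH2Cl (3 equiv), n-BuLi (2.5 equiv), THF, −78 °C to rt; then 2 M NaOH, 30% H2O2, 0 °C to rt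
Reagents that add atoms: bromochloromethane, ClCBr; hydrogen peroxide, OO
Why: Matteson homologation with (chloromethyl)lithium inserts the C1′ methylene group into the C2′–B bond with retention of configuration, and alkaline peroxide oxidation of the resulting primary boronic ester gives the alcohol.

Step 12
Reactants: 21 (2S,6S)-7-[(tert-butyldimethylsilyl)oxy]-2-[(1S,4R)-5,6-dimethoxy-4-methyl-1,2,3,4-tetrahydronaphthalen-1-yl]-6-methylheptan-1-ol
Product: 22 tert-butyl{[(2S,6S)-7-[(tert-butyldimethylsilyl)oxy]-2-[(1S,4R)-5,6-dimethoxy-4-methyl-1,2,3,4-tetrahydronaphthalen-1-yl]-6-methylheptyl]oxy}dimethylsilane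
Conditions: TBSCl, imidazole, DMF, rt
Reagents that add atoms: tert-butyldimethylsilyl chloride, CC(C)(C)[Si](C)(C)Cl
Why: Silylation masks the new primary alcohol so that the following organolithium step is directed only by the aryl methoxy groups.

Step 13
Reactants: 22 tert-butyl{[(2S,6S)-7-[(tert-butyldimethylsilyl)oxy]-2-[(1S,4R)-5,6-dimethoxy-4-methyl-1,2,3,4-tetrahydronaphthalen-1-yl]-6-methylheptyl]oxy}dimethylsilane
Product: 24 (5R,8S)-8-[(2S,6S)-1,7-bis[(tert-butyldimethylsilyl)oxy]-6-methylheptan-2-yl]-3,4-dimethoxy-5-methyl-5,6,7,8-tetrahydronaphthalene-2-carboxylic acid, via aryllithium 23 (not isolated)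
Conditions: n-BuLi (2.5 equiv), TMEDA, Et2O, 0 °C to rt; then CO2, −78 °C to rt; cold 1 M HCl
Reagents that add atoms: carbon dioxide, O=C=O
Why: Directed ortho-metalation followed by carboxylation: the C3 methoxy group directs lithiation to C2, the only ring position ortho to an oxygen substituent, and the aryllithium is trapped by CO2.

Step 14
Reactants: 24 (5R,8S)-8-[(2S,6S)-1,7-bis[(tert-butyldimethylsilyl)oxy]-6-methylheptan-2-yl]-3,4-dimethoxy-5-methyl-5,6,7,8-tetrahydronaphthalene-2-carboxylic acid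
Product: 25 (5R,8S)-8-[(2S,6S)-1,7-dihydroxy-6-methylheptan-2-yl]-3,4-dihydroxy-5-methyl-5,6,7,8-tetrahydronaphthalene-2-carboxylic acid
Conditions: BBr3 (8 equiv), CH2Cl2, −78 to 0 °C; then H2O
Reagents that add atoms: none
Why: Boron tribromide cleaves the two aryl methyl ethers (Lewis acid–base adduct, then SN2 demethylation by bromide) and the two silyl ethers in one operation; no stereocentre is involved.

Compound list
1 | 2,3-dimethoxyphenylboronic acid | COc1cccc(B(O)O)c1OC | starting material
2 | methyl (E)-but-2-enoate | C/C=C/C(=O)OC | starting material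
3 | methyl (3R)-3-(2,3-dimethoxyphenyl)butanoate | C[C@H](CC(=O)OC)c1cccc(OC)c1OC | intermediate
4 | (3R)-3-(2,3-dimethoxyphenyl)butanoic acid | C[C@H](CC(=O)O)c1cccc(OC)c1OC | intermediate
5 | 1,3-dioxoisoindolin-2-yl (3R)-3-(2,3-dimethoxyphenyl)butanoate | C[C@H](CC(=O)ON1C(=O)c2ccccc2C1=O)c1cccc(OC)c1OC | intermediate
6 | phenyl vinyl sulfone | C=CS(=O)(=O)c1ccccc1 | starting material
7 | (4R)-5,6-dimethoxy-4-methyl-1-(phenylsulfonyl)-1,2,3,4-tetrahydronaphthalene (both C1 epimers) | O=S(=O)(c1ccccc1)C1CC[C@@H](C)c2c1ccc(OC)c2OC | intermediate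
8 | (1R)-7,8-dimethoxy-1-methyl-1,2-dihydronaphthalene | C1=CC[C@@H](C)c2c1ccc(OC)c2OC | intermediate
9 | 2-[(1R,4R)-5,6-dimethoxy-4-methyl-1,2,3,4-tetrahydronaphthalen-1-yl]-4,4,5,5-tetramethyl-1,3,2-dioxaborolane | CC1(C)OB(OC1(C)C)[C@@H]2CC[C@@H](C)c3c2ccc(OC)c3OC | intermediate
10 | (2R)-3-bromo-2-methylpropan-1-ol | C[C@H](CO)CBr | starting material
11 | [(2R)-3-bromo-2-methylpropoxy](tert-butyl)dimethylsilane | C[C@H](CO[Si](C)(C)C(C)(C)C)CBr | intermediate
12 | oxetane | C1COC1 | starting material
13 | [(2R)-3-[(tert-butyldimethylsilyl)oxy]-2-methylpropyl]magnesium bromide | C[C@H](CO[Si](C)(C)C(C)(C)C)C[Mg]Br | intermediate (not isolated)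
14 | (5S)-6-[(tert-butyldimethylsilyl)oxy]-5-methylhexan-1-ol | C[C@H](CO[Si](C)(C)C(C)(C)C)CCCCO | intermediate
15 | (5S)-6-[(tert-butyldimethylsilyl)oxy]-5-methylhexyl N,N-diisopropylcarbamate | C[C@H](CO[Si](C)(C)C(C)(C)C)CCCCOC(=O)N(C(C)C)C(C)C | intermediate
16 | (1R,5S)-6-[(tert-butyldimethylsilyl)oxy]-1-lithio-5-methylhexyl N,N-diisopropylcarbamate (sparteine complex) | C[C@H](CO[Si](C)(C)C(C)(C)C)CCC[C@@H]([Li])OC(=O)N(C(C)C)C(C)C | intermediate (not isolated)
17 | lithium [(1R,5S)-6-[(tert-butyldimethylsilyl)oxy]-1-[(diisopropylcarbamoyl)oxy]-5-methylhexyl][(1R,4R)-5,6-dimethoxy-4-methyl-1,2,3,4-tetrahydronaphthalen-1-yl](pinacolato)borate | C[C@H](CO[Si](C)(C)C(C)(C)C)CCC[C@@H]([B-]1(OC(C)(C)C(C)(C)O1)[C@@H]2CC[C@@H](C)c3c2ccc(OC)c3OC)OC(=O)N(C(C)C)C(C)C.[Li+] | intermediate (not isolated)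
18 | 2-[(1S,5S)-6-[(tert-butyldimethylsilyl)oxy]-1-[(1S,4R)-5,6-dimethoxy-4-methyl-1,2,3,4-tetrahydronaphthalen-1-yl]-5-methylhexyl]-4,4,5,5-tetramethyl-1,3,2-dioxaborolane | C[C@H](CO[Si](C)(C)C(C)(C)C)CCC[C@H](B1OC(C)(C)C(C)(C)O1)[C@@H]2CC[C@@H](C)c3c2ccc(OC)c3OC | intermediate
19 | lithium (chloromethyl)[(1S,5S)-6-[(tert-butyldimethylsilyl)oxy]-1-[(1S,4R)-5,6-dimethoxy-4-methyl-1,2,3,4-tetrahydronaphthalen-1-yl]-5-methylhexyl](pinacolato)borate | C[C@H](CO[Si](C)(C)C(C)(C)C)CCC[C@H]([B-]1(CCl)OC(C)(C)C(C)(C)O1)[C@@H]2CC[C@@H](C)c3c2ccc(OC)c3OC.[Li+] | intermediate (not isolated)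
20 | 2-[(2S,6S)-7-[(tert-butyldimethylsilyl)oxy]-2-[(1S,4R)-5,6-dimethoxy-4-methyl-1,2,3,4-tetrahydronaphthalen-1-yl]-6-methylheptyl]-4,4,5,5-tetramethyl-1,3,2-dioxaborolane | C[C@H](CO[Si](C)(C)C(C)(C)C)CCC[C@H](CB1OC(C)(C)C(C)(C)O1)[C@@H]2CC[C@@H](C)c3c2ccc(OC)c3OC | intermediate (not isolated)
21 | (2S,6S)-7-[(tert-butyldimethylsilyl)oxy]-2-[(1S,4R)-5,6-dimethoxy-4-methyl-1,2,3,4-tetrahydronaphthalen-1-yl]-6-methylheptan-1-ol | C[C@H](CO[Si](C)(C)C(C)(C)C)CCC[C@H](CO)[C@@H]1CC[C@@H](C)c2c1ccc(OC)c2OC | intermediate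
22 | tert-butyl{[(2S,6S)-7-[(tert-butyldimethylsilyl)oxy]-2-[(1S,4R)-5,6-dimethoxy-4-methyl-1,2,3,4-tetrahydronaphthalen-1-yl]-6-methylheptyl]oxy}dimethylsilane | C[C@H](CO[Si](C)(C)C(C)(C)C)CCC[C@H](CO[Si](C)(C)C(C)(C)C)[C@@H]1CC[C@@H](C)c2c1ccc(OC)c2OC | intermediate
23 | [(5R,8S)-8-[(2S,6S)-1,7-bis[(tert-butyldimethylsilyl)oxy]-6-methylheptan-2-yl]-3,4-dimethoxy-5-methyl-5,6,7,8-tetrahydronaphthalen-2-yl]lithium | C[C@H](CO[Si](C)(C)C(C)(C)C)CCC[C@H](CO[Si](C)(C)C(C)(C)C)[C@@H]1CC[C@@H](C)c2c1cc([Li])c(OC)c2OC | intermediate (not isolated)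
24 | (5R,8S)-8-[(2S,6S)-1,7-bis[(tert-butyldimethylsilyl)oxy]-6-methylheptan-2-yl]-3,4-dimethoxy-5-methyl-5,6,7,8-tetrahydronaphthalene-2-carboxylic acid | C[C@H](CO[Si](C)(C)C(C)(C)C)CCC[C@H](CO[Si](C)(C)C(C)(C)C)[C@@H]1CC[C@@H](C)c2c1cc(C(=O)O)c(OC)c2OC | intermediate
25 | (5R,8S)-8-[(2S,6S)-1,7-dihydroxy-6-methylheptan-2-yl]-3,4-dihydroxy-5-methyl-5,6,7,8-tetrahydronaphthalene-2-carboxylic acid | C[C@H](CO)CCC[C@H](CO)[C@@H]1CC[C@@H](C)c2c1cc(C(=O)O)c(O)c2O | target

Total step count: 14. Longest linear sequence: 11 steps (steps 1–6 and 10–14, from 1 to 25).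

Steps most likely to fail

1. Step 4 (proposed new method). The primary radical may undergo the 1,2-aryl shift or be reduced before it adds to the sulfone, and the adduct radical may oligomerise or be reduced instead of closing onto the arene. The fallback uses known chemistry and makes the two bonds one after the other; it sets out from acid 4. Oxalyl chloride gives (3R)-3-(2,3-dimethoxyphenyl)butanoyl chloride F1, and diazomethane converts this into the diazoketone (4R)-1-diazo-4-(2,3-dimethoxyphenyl)pentan-2-one F2. Wolff rearrangement (silver benzoate PhCO2Ag, Et3N, aqueous dioxane; Arndt–Eistert homologation) then gives (4R)-4-(2,3-dimethoxyphenyl)pentanoic acid F3. Friedel–Crafts cyclisation in Eaton's reagent (P2O5 in MeSO3H), para to the methoxy group, should give the tetralone (4R)-5,6-dimethoxy-4-methyl-3,4-dihydronaphthalen-1(2H)-one F4. NaBH4 reduction gives the alcohol (4R)-5,6-dimethoxy-4-methyl-1,2,3,4-tetrahydronaphthalen-1-ol F5, and acid-catalysed dehydration (p-TsOH, toluene, 80 °C) comes back to the route at alkene 8.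

2. Step 5. Reversible deprotonation at the sulfonyl-bearing carbon may stall the elimination, and long exposure to strong base may move the double bond toward C5 and erode its configuration. The fallback sets out from active ester 5: the annulation of step 4 is run with phenyl vinyl sulfoxide in place of 6 to give the sulfoxide (4R)-5,6-dimethoxy-4-methyl-1-(phenylsulfinyl)-1,2,3,4-tetrahydronaphthalene F6. Its thermal syn-elimination of benzenesulfenic acid (toluene, NaHCO3, 100 °C) needs no strong base and comes back to the route at alkene 8.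

3. Step 14. Excess BBr3 may convert the primary carbinols into bromides, or cleavage of the hindered C4 methyl ether may stay incomplete. The fallback sets out from acid 24: fluoride desilylation (Bu4NF, THF) gives the diol (5R,8S)-8-[(2S,6S)-1,7-dihydroxy-6-methylheptan-2-yl]-3,4-dimethoxy-5-methyl-5,6,7,8-tetrahydronaphthalene-2-carboxylic acid F7. Demethylation with AlCl3 and ethanethiol (hard acid with soft nucleophile, CH2Cl2, 0 °C) then comes back to the route at target 25.

Further compounds
F1 | step 4 | (3R)-3-(2,3-dimethoxyphenyl)butanoyl chloride | C[C@H](CC(=O)Cl)c1cccc(OC)c1OC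
F2 | step 4 | (4R)-1-diazo-4-(2,3-dimethoxyphenyl)pentan-2-one | C[C@H](CC(=O)C=[N+]=[N-])c1cccc(OC)c1OC
F3 | step 4 | (4R)-4-(2,3-dimethoxyphenyl)pentanoic acid | C[C@H](CCC(=O)O)c1cccc(OC)c1OC
F4 | step 4 | (4R)-5,6-dimethoxy-4-methyl-3,4-dihydronaphthalen-1(2H)-one | O=C1CC[C@@H](C)c2c1ccc(OC)c2OC
F5 | step 4 | (4R)-5,6-dimethoxy-4-methyl-1,2,3,4-tetrahydronaphthalen-1-ol (both C1 epimers) | OC1CC[C@@H](C)c2c1ccc(OC)c2OC
F6 | step 5 | (4R)-5,6-dimethoxy-4-methyl-1-(phenylsulfinyl)-1,2,3,4-tetrahydronaphthalene (mixture at C1 and at sulfur) | O=S(c1ccccc1)C1CC[C@@H](C)c2c1ccc(OC)c2OC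
F7 | step 14 | (5R,8S)-8-[(2S,6S)-1,7-dihydroxy-6-methylheptan-2-yl]-3,4-dimethoxy-5-methyl-5,6,7,8-tetrahydronaphthalene-2-carboxylic acid | C[C@H](CO)CCC[C@H](CO)[C@@H]1CC[C@@H](C)c2c1cc(C(=O)O)c(OC)c2OC
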